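The flask held 0.47 M of electrophile and 0.423 M of solid nucleophile, with free base in excess. None of the nucleophile was in solution at the start, and its solubility was 30 mM.

electrophile 0.47 M; free base 3.00 equiv; solid nucleophile 0.900 equiv; time 4.0 d
1. part of the electrophile that has reacted at 4.0 d
2. share of free nucleophile in free nucleophile and protonated nucleophile together, at 4.0 d
- as a solid, counted per litre of solution: solid nucleophile
- at the start none of the solid nucleophile is in solution
- run time (flask): 4.0 d

    electrophile + nucleophile → acid set free + product (k1 = 0.57 M⁻¹ h⁻¹)
    nucleophile + acid set free ⇌ protonated nucleophile, settled at all times (K2 = 10000 M⁻¹)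
    acid set free + free base ⇌ salt of the base (K3 = 860 M⁻¹, k3 = 0.66 M⁻¹ h⁻¹)
    acid set free → by-product carried off (k4 = 0.46 h⁻¹)
    solid nucleophile ⇌ nucleophile, rate k5*(cs5 - [nucleophile]) while solid is left; crystals form when [nucleophile] > cs5 (cs5 = 30 mM, k5 = 0.066 h⁻¹)

I call the first asked value c and the second fr.

I integrated the dissolution rate, the coefficient 0.066 h⁻¹ times the gap between solubility and [nucleophile]. With [nucleophile] at zero that rate is highest, so its integral over the run gives the supply ceiling, the largest amount of nucleophile that can enter solution in the time:

0.066 h⁻¹ × 30 mM × 4.0 d = 0.190 M

With the electrophile as charged, dissolved nucleophile was consumed with a pseudo-first-order constant of 0.268 h⁻¹, larger than 0.066 h⁻¹, so I took dissolution as the rate-limiting step. The half-life of nucleophile by step 1 alone, the electrophile as charged, was 0.11 d, short against 4.0 d, so I balanced feed against consumption: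

[nucleophile] = 0.066 h⁻¹ × 30 mM / (0.066 h⁻¹ + 0.268 h⁻¹) = 5.93 mM

By this reckoning the amount dissolved came to 0.153 M, or 32.4% of the electrophile. My figure for c counted all of it as reacted, so it stood high by whatever stayed in solution as nucleophile or protonated nucleophile, and it gave no value for fr.

Then I turned the settings by hand. A longer time raises the supply in proportion, and so raises c. More electrophile shares a supply under the same ceiling, so c falls. In this flask more solid adds nothing to the supply by my reckoning, since the charge already exceeds the amount dissolved. Free base does not appear in the dissolution rate; it enters by taking up acid set free.

The forecast gave 26% and 8.8%, below my figure for c, holding that “The run is limited by dissolution of the solid nucleophile”.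

The simulation gave 23.2% for c and 12.1% for fr, and both values of the forecast stood within the tolerance.

Moved alone up or down by the same factor, the settings shifted c in the order time (7.7 points), then electrophile (3.8 points), then free base (0.54 points), then solid nucleophile (under 0.05 points). A shift of 5 points took a time of 3.22 d or 4.78 d. In this flask the solid lost by 4.00 d was 0.160 M, which is 84.2% of the supply ceiling. In the neighbour flask with 0.12 M of electrophile, the same ceiling of 0.190 M stood above its solid charge of 0.108 M, and its solid nucleophile stood at 0% at 4.00 d.

The rate constants were set for the occasion.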